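**Retrosynthetic overview**
- Target ⇐ (13S)-labd-8(17)-ene-15,19-diol (C15 formylation, C19 oxidation) ⇐ 3-oxo-labd-8(17)-ene 19,15-diester (C3 deoxygenation, hydride cleavage of both esters).
- Key disconnection: C4–C5 and C9–C10, formed in one oxidative radical cascade of an acyclic (E,E)-dienyl α-methyl β-keto ester. Ring A closes first, ring B second, and copper-mediated termination gives the 8(17)-alkene; a chiral ester auxiliary sets the absolute configuration.
- Acyclic precursor ⇐ propanoate enolate + C14 (4E,8E)-dienoic acid, whose two (E)-trisubstituted alkenes come from two [3,3] rearrangements (Claisen, then Ireland–Claisen) of isopropenyl carbinols.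
- C13 ⇐ copper-catalysed asymmetric conjugate addition of a C6 Grignard reagent to methyl crotonate.

Assumption: the numbered starting materials are bought (isopropenylmagnesium bromide as its THF solution); (−)-8-phenylmenthol serves only as a recoverable ester auxiliary and leaves no atom in the target.

**Step 1**
Reactants: 1 5-bromo-2-methylpent-1-ene; 2 methyl (E)-but-2-enoate
Product: 4 methyl (3S)-3,7-dimethyloct-7-enoate, via 4-methylpent-4-enylmagnesium bromide 3 (not isolated)
Conditions: Mg, Et2O, 35 °C; then 2, CuI (2 mol %), Tol-BINAP (3 mol %, the enantiomer that gives 3S), t-BuOMe, −40 °C; 1 M HCl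
Reagents that add atoms: none
Why: Copper-catalysed asymmetric conjugate addition of a primary alkyl Grignard reagent to an (E)-enoate, in which the Tol-BINAP–copper complex delivers the alkyl group to one face of C3 and so sets the future C13 centre as S (high ee expected; the ligand sense must be confirmed by rotation).

**Step 2**
Reactants: 4 methyl (3S)-3,7-dimethyloct-7-enoate
Product: 5 methyl (3S,6RS)-6-hydroxy-3,7-dimethyloct-7-enoate
Conditions: SeO2 (0.3 equiv), t-BuOOH (2.5 equiv), CH2Cl2, 23 °C
Reagents that add atoms: selenium dioxide, O=[Se]=O; tert-butyl hydroperoxide, CC(C)(C)OO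
Why: SeO2 allylic oxidation (ene reaction, then [2,3]-sigmatropic shift) of a 1,1-disubstituted alkene attacks the allylic CH2 in preference to the CH3 and returns the double bond to the terminus; the new carbinol centre is uncontrolled and is destroyed in step 3.

**Step 3**
Reactants: 5 methyl (3S,6RS)-6-hydroxy-3,7-dimethyloct-7-enoate; 6 ethyl vinyl ether
Product: 8 methyl (3S,6E)-3,7-dimethyl-10-oxodec-6-enoate, via allyl vinyl ether 7 (not isolated)
Conditions: 6 (solvent), Hg(OAc)2 (10 mol %), 35 °C; then PhMe, 140 °C (sealed tube)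
Reagents that add atoms: none
Why: Vinyl transetherification followed by aliphatic Claisen rearrangement through a chair with the ester-bearing chain equatorial gives the (E)-trisubstituted alkene (about 9:1 E:Z, the Z isomer being removed on AgNO3-impregnated silica) and the aldehyde two carbons further on; no stereocentre is formed.

**Step 4**
Reactants: 8 methyl (3S,6E)-3,7-dimethyl-10-oxodec-6-enoate; 9 isopropenylmagnesium bromide; 10 acetic anhydride
Product: 12 methyl (3S,6E,10RS)-10-acetoxy-3,7,11-trimethyldodeca-6,11-dienoate, via BrMg alkoxide 11 (not isolated)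
Conditions: 9 (1.1 equiv), THF, −78 °C; then 10 (3 equiv), DMAP (5 mol %), −78 to 23 °C
Reagents that add atoms: none
Why: Grignard 1,2-addition is far faster to the aldehyde than to the methyl ester at −78 °C and the alkoxide is O-acetylated in the same flask; the carbinol centre forms as a mixture and is destroyed in step 5.

**Step 5**
Reactants: 12 methyl (3S,6E,10RS)-10-acetoxy-3,7,11-trimethyldodeca-6,11-dienoate
Product: 15 (4E,8E,12S)-14-methoxy-4,8,12-trimethyl-14-oxotetradeca-4,8-dienoic acid, via bis-silyl ketene acetal 13 (not isolated), via trimethylsilyl ester 14 (not isolated)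
Conditions: LiN(iPr)2 (2.4 equiv), Me3SiCl (4 equiv), THF, −78 °C, then 60 °C; 1 M HCl
Reagents that add atoms: none
Why: Ireland–Claisen rearrangement of the acetate-derived silyl ketene acetal through a chair with the chain equatorial gives the second (E)-trisubstituted alkene (> 95:5) and the free acid, while the ketene acetal formed at the methyl ester reverts to the ester on work-up; no stereocentre is formed and C12 is untouched.

**Step 6**
Reactants: 15 (4E,8E,12S)-14-methoxy-4,8,12-trimethyl-14-oxotetradeca-4,8-dienoic acid; 16 propanoyl chloride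
Product: 19 1-[(1R,2S,5R)-5-methyl-2-(2-phenylpropan-2-yl)cyclohexyl] 16-methyl (2RS,6E,10E,14S)-2,6,10,14-tetramethyl-3-oxohexadeca-6,10-dienedioate, via auxiliary propanoate 17 (not isolated), via acyl imidazolide 18 (not isolated)
Conditions: (a) (−)-8-phenylmenthol (1.15 equiv), n-BuLi, THF, −78 °C; 16, to 0 °C; LiN(iPr)2 (2.3 equiv), −78 °C; (b) 15, CDI, THF, 23 °C; (b) into (a), −78 to −20 °C; AcOH
Reagents that add atoms: (−)-8-phenylmenthol [(1R,2S,5R)-5-methyl-2-(2-phenylpropan-2-yl)cyclohexan-1-ol], O[C@@H]1C[C@H](C)CC[C@H]1C(C)(C)c1ccccc1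
Why: Crossed Claisen-type C-acylation of the propanoate enolate by the acyl imidazolide, which is far more electrophilic than the remote methyl ester, gives the α-methyl β-keto ester (the second equivalent of base holds it as its enolate); C2 forms as a mixture and becomes the radical carbon in step 7.

**Step 7 (key step)**
Reactants: 19 the acyclic β-keto ester
Product: 20 19-[(1R,2S,5R)-5-methyl-2-(2-phenylpropan-2-yl)cyclohexyl] 15-methyl (13S)-3-oxolabd-8(17)-ene-15,19-dioate (4β-ester, 5α-H, 9α-H, 10β-methyl)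
Conditions: Mn(OAc)3·2H2O (2.2 equiv), Cu(OAc)2·H2O (1.0 equiv), degassed AcOH, 25 °C
Reagents that add atoms: none
Why: Mn(OAc)3-mediated oxidative free-radical polyene cyclisation: the trivalent-manganese enolate loses divalent manganese to give the electrophilic tertiary C4 radical, which closes ring A 6-endo onto C5 and then, as the C10 radical, ring B 6-endo onto C9 through a chair–chair array (ester axial, both (E)-alkenes placing H5 and H9 trans to the C10 methyl), the phenyl group of the auxiliary shields one face of the radical as known for this auxiliary with 2-methyl-3-oxo esters so that the natural-series diastereomer dominates (about 9:1, minor isomer removed by chromatography), and divalent copper oxidises the tertiary C8 radical with loss of a methyl hydrogen to give the exocyclic 8(17)-alkene.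

**Step 8**
Reactants: 20 the 3-oxo bicyclic diester
Product: 22 19-[(1R,2S,5R)-5-methyl-2-(2-phenylpropan-2-yl)cyclohexyl] 15-methyl (13S)-labd-8(17)-ene-15,19-dioate, via tosylhydrazone 21 (not isolated)
Conditions: TsNHNH2, MeOH, 60 °C; evaporate; catecholborane, CHCl3, 0 to 23 °C; NaOAc·3H2O, 61 °C
Reagents that add atoms: none
Why: Caglioti-type tosylhydrazone reduction in Kabalka's mild form (hydroboration of C=N, loss of sulfinate, loss of N2 from the diazene) turns C3=O into CH2 without acid or base able to move the 8(17)-alkene or attack the esters; no stereocentre is formed or lost because C4 is quaternary.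

**Step 9**
Reactants: 22 the deoxygenated diester
Product: 23 (13S)-labd-8(17)-ene-15,19-diol
Conditions: LiAlH4 (3 equiv), THF, 0 to 66 °C; aqueous work-up
Reagents that add atoms: none
Why: Hydride reduction of both esters gives the two primary alcohols and releases the auxiliary alcohol for recovery; the hindered axial C19 ester needs reflux, while the isolated alkene and all stereocentres are inert.

**Step 10**
Reactants: 23 (13S)-labd-8(17)-ene-15,19-diol
Product: 24 (13S)-19-hydroxylabd-8(17)-en-15-yl formate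
Conditions: HCO2Ac (1.05 equiv), pyridine, CH2Cl2, −40 °C
Reagents that add atoms: acetic formic anhydride, O=COC(C)=O
Why: Chemoselective O-formylation, the unhindered C15 alcohol reacting much faster than the neopentyl axial C19 alcohol that is flanked by quaternary C4 and the 1,3-diaxial C20 methyl; no stereocentre is affected.

**Step 11**
Reactants: 24 (13S)-19-hydroxylabd-8(17)-en-15-yl formate
Product: 25 (13S)-15-(formyloxy)labd-8(17)-en-19-oic acid (target)
Conditions: CrO3, H2SO4, H2O, acetone, 0 °C
Reagents that add atoms: water, O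
Why: Jones oxidation of the neopentyl primary alcohol through the aldehyde hydrate gives the C19 acid; the formate and the isolated exocyclic alkene tolerate brief cold chromic acid and quaternary C4 cannot epimerise.

**Compound list**
1 | 5-bromo-2-methylpent-1-ene | C=C(C)CCCBr | starting material
2 | methyl (E)-but-2-enoate | C/C=C/C(=O)OC | starting material
3 | (4-methylpent-4-en-1-yl)magnesium bromide | C=C(C)CCC[Mg]Br | intermediate (not isolated)
4 | methyl (3S)-3,7-dimethyloct-7-enoate | C=C(C)CCC[C@H](C)CC(=O)OC | intermediate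
5 | methyl (3S,6RS)-6-hydroxy-3,7-dimethyloct-7-enoate | C=C(C)C(O)CC[C@H](C)CC(=O)OC | intermediate
6 | ethyl vinyl ether | C=COCC | starting material
7 | methyl (3S,6RS)-6-(ethenyloxy)-3,7-dimethyloct-7-enoate | C=COC(CC[C@H](C)CC(=O)OC)C(C)=C | intermediate (not isolated)
8 | methyl (3S,6E)-3,7-dimethyl-10-oxodec-6-enoate | O=CCC/C(C)=C/CC[C@H](C)CC(=O)OC | intermediate
9 | isopropenylmagnesium bromide (prop-1-en-2-ylmagnesium bromide) | C=C(C)[Mg]Br | starting material
10 | acetic anhydride | CC(=O)OC(C)=O | starting material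
11 | bromomagnesium alkoxide of methyl (3S,6E,10RS)-10-hydroxy-3,7,11-trimethyldodeca-6,11-dienoate | C=C(C)C(O[Mg]Br)CC/C(C)=C/CC[C@H](C)CC(=O)OC | intermediate (not isolated)
12 | methyl (3S,6E,10RS)-10-acetoxy-3,7,11-trimethyldodeca-6,11-dienoate | C=C(C)C(OC(C)=O)CC/C(C)=C/CC[C@H](C)CC(=O)OC | intermediate
13 | bis(trimethylsilyl) ketene acetal of 12 (acetate and methyl ester both enol-silylated) | C=C(O[Si](C)(C)C)OC(CC/C(C)=C/CC[C@H](C)C=C(OC)O[Si](C)(C)C)C(C)=C | intermediate (not isolated)
14 | trimethylsilyl ester of 15 with the methyl ester still as its silyl ketene acetal | C[Si](C)(C)OC(=O)CC/C(C)=C/CC/C(C)=C/CC[C@H](C)C=C(OC)O[Si](C)(C)C | intermediate (not isolated)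
15 | (4E,8E,12S)-14-methoxy-4,8,12-trimethyl-14-oxotetradeca-4,8-dienoic acid | OC(=O)CC/C(C)=C/CC/C(C)=C/CC[C@H](C)CC(=O)OC | intermediate
16 | propanoyl chloride | CCC(Cl)=O | starting material
17 | (1R,2S,5R)-5-methyl-2-(2-phenylpropan-2-yl)cyclohexyl propanoate | CCC(=O)O[C@@H]1C[C@H](C)CC[C@H]1C(C)(C)c1ccccc1 | intermediate (not isolated)
18 | methyl (3S,6E,10E)-14-(1H-imidazol-1-yl)-3,7,11-trimethyl-14-oxotetradeca-6,10-dienoate | O=C(CC/C(C)=C/CC/C(C)=C/CC[C@H](C)CC(=O)OC)n1ccnc1 | intermediate (not isolated)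
19 | 1-[(1R,2S,5R)-5-methyl-2-(2-phenylpropan-2-yl)cyclohexyl] 16-methyl (2RS,6E,10E,14S)-2,6,10,14-tetramethyl-3-oxohexadeca-6,10-dienedioate | CC(C(=O)CC/C(C)=C/CC/C(C)=C/CC[C@H](C)CC(=O)OC)C(=O)O[C@@H]1C[C@H](C)CC[C@H]1C(C)(C)c1ccccc1 | intermediate
20 | 19-[(1R,2S,5R)-5-methyl-2-(2-phenylpropan-2-yl)cyclohexyl] 15-methyl (13S)-3-oxolabd-8(17)-ene-15,19-dioate | C=C1CC[C@@H]2[C@](C)(CCC(=O)[C@]2(C)C(=O)O[C@@H]3C[C@H](C)CC[C@H]3C(C)(C)c4ccccc4)[C@H]1CC[C@H](C)CC(=O)OC | intermediate
21 | C3 (4-methylbenzenesulfonyl)hydrazone of 20 | C=C1CC[C@@H]2[C@](C)(CCC(=NNS(=O)(=O)c3ccc(C)cc3)[C@]2(C)C(=O)O[C@@H]4C[C@H](C)CC[C@H]4C(C)(C)c5ccccc5)[C@H]1CC[C@H](C)CC(=O)OC | intermediate (not isolated)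
22 | 19-[(1R,2S,5R)-5-methyl-2-(2-phenylpropan-2-yl)cyclohexyl] 15-methyl (13S)-labd-8(17)-ene-15,19-dioate | C=C1CC[C@@H]2[C@](C)(CCC[C@]2(C)C(=O)O[C@@H]3C[C@H](C)CC[C@H]3C(C)(C)c4ccccc4)[C@H]1CC[C@H](C)CC(=O)OC | intermediate
23 | (13S)-labd-8(17)-ene-15,19-diol | C=C1CC[C@@H]2[C@](C)(CCC[C@]2(C)CO)[C@H]1CC[C@H](C)CCO | intermediate
24 | (13S)-19-hydroxylabd-8(17)-en-15-yl formate | C=C1CC[C@@H]2[C@](C)(CCC[C@]2(C)CO)[C@H]1CC[C@H](C)CCOC=O | intermediate
25 | (13S)-15-(formyloxy)labd-8(17)-en-19-oic acid, (1S,4aR,5S,8aR)-5-[(3S)-5-(formyloxy)-3-methylpentyl]-1,4a-dimethyl-6-methylidenedecahydronaphthalene-1-carboxylic acid | C=C1CC[C@@H]2[C@](C)(CCC[C@]2(C)C(=O)O)[C@H]1CC[C@H](C)CCOC=O | target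

**Total step count:** 11. **Longest linear sequence:** 11 (steps 1–11; the auxiliary propanoate is made and used in the flask of step 6).

**Steps most likely to fail, with fallbacks**

Step 7 (radical bicyclisation: yield, facial control and the exo/endo alkene ratio at C8). The fallback sets out from 19 and generates and terminates the radical differently. Selenenylation with PhSeCl and pyridine in CH2Cl2 gives the α-phenylselanyl β-keto ester F1. Photolysis of F1 (sunlamp, benzene, 10 °C) runs the same chair–chair cascade as a phenylseleno-group-transfer radical bicyclisation and gives the 8-phenylselanyl bicyclic keto diester F2. Oxidation with H2O2 and pyridine at 0 °C, followed by selenoxide syn-elimination, which for geometric reasons takes a methyl hydrogen, returns to the route at 20.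

Step 8 (condensation at the hindered C3 ketone next to quaternary C4). The fallback sets out from 20 and removes the oxygen by radical deoxygenation. NaBH4 in MeOH at 0 °C gives the 3-hydroxy diester F3. 1,1'-Thiocarbonyldiimidazole in 1,2-dichloroethane at 80 °C converts it into the imidazolyl thiocarbonate F4. Bu3SnH and AIBN in toluene at 110 °C (Barton–McCombie) return to the route at 22.

Step 10 (discrimination of the two primary alcohols by a small formyl donor). The fallback sets out from 23 and differentiates the alcohols with a bulky silyl group. TBSCl (1.05 equiv) and imidazole at −20 °C give the C15 silyl ether F5. Dess–Martin periodinane gives the C19 aldehyde F6, and NaClO2, NaH2PO4 and 2-methyl-2-butene give the silyl-protected acid F7. Bu4NF frees imbricatolic acid F8, and acetic formic anhydride with pyridine (the mixed anhydride at the hindered acid is hydrolysed on work-up) returns to the route at 25.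

**Further compounds**
F1 | step 7 | 1-[(1R,2S,5R)-5-methyl-2-(2-phenylpropan-2-yl)cyclohexyl] 16-methyl (6E,10E,14S)-2,6,10,14-tetramethyl-3-oxo-2-(phenylselanyl)hexadeca-6,10-dienedioate | CC([Se]c1ccccc1)(C(=O)CC/C(C)=C/CC/C(C)=C/CC[C@H](C)CC(=O)OC)C(=O)O[C@@H]1C[C@H](C)CC[C@H]1C(C)(C)c1ccccc1
F2 | step 7 | 8-(phenylselanyl) analogue of 20 with saturated C8 bearing the C17 methyl (C8 configuration not controlled) | CC1([Se]c3ccccc3)CC[C@@H]2[C@](C)(CCC(=O)[C@]2(C)C(=O)O[C@@H]3C[C@H](C)CC[C@H]3C(C)(C)c4ccccc4)[C@H]1CC[C@H](C)CC(=O)OC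
F3 | step 8 | 19-[(1R,2S,5R)-5-methyl-2-(2-phenylpropan-2-yl)cyclohexyl] 15-methyl (13S)-3-hydroxylabd-8(17)-ene-15,19-dioate (C3 configuration not controlled) | C=C1CC[C@@H]2[C@](C)(CCC(O)[C@]2(C)C(=O)O[C@@H]3C[C@H](C)CC[C@H]3C(C)(C)c4ccccc4)[C@H]1CC[C@H](C)CC(=O)OC
F4 | step 8 | 3-O-(1H-imidazol-1-ylcarbonothioyl) derivative of F3 | C=C1CC[C@@H]2[C@](C)(CCC(OC(=S)n3ccnc3)[C@]2(C)C(=O)O[C@@H]3C[C@H](C)CC[C@H]3C(C)(C)c4ccccc4)[C@H]1CC[C@H](C)CC(=O)OC
F5 | step 10 | (13S)-15-[(tert-butyldimethylsilyl)oxy]labd-8(17)-en-19-ol | C=C1CC[C@@H]2[C@](C)(CCC[C@]2(C)CO)[C@H]1CC[C@H](C)CCO[Si](C)(C)C(C)(C)C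
F6 | step 10 | (13S)-15-[(tert-butyldimethylsilyl)oxy]labd-8(17)-en-19-al | C=C1CC[C@@H]2[C@](C)(CCC[C@]2(C)C=O)[C@H]1CC[C@H](C)CCO[Si](C)(C)C(C)(C)C
F7 | step 10 | (13S)-15-[(tert-butyldimethylsilyl)oxy]labd-8(17)-en-19-oic acid | C=C1CC[C@@H]2[C@](C)(CCC[C@]2(C)C(=O)O)[C@H]1CC[C@H](C)CCO[Si](C)(C)C(C)(C)C
F8 | step 10 | imbricatolic acid, (13S)-15-hydroxylabd-8(17)-en-19-oic acid | C=C1CC[C@@H]2[C@](C)(CCC[C@]2(C)C(=O)O)[C@H]1CC[C@H](C)CCO
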